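**Plan**

Numbering: ring A = C1–C2–C3–C4–C5–C10, ring B = C5–C6–C7–C8–C9–C10; C14 is the methyl on C5, C15 the methyl on C4, C11–C13 the isopropenyl group on C7; β is the face of C14; PMB = 4-methoxybenzyl.

- Retrosynthesis: the two 3-methylbut-2-enoates come off last, then the C7–C11 bond (enolate alkenylation), then the C8 ketone is traced back to an 8-methoxy-7-en-6-one (1,3-carbonyl transposition), and finally C5–C10 and C3–C4 are cut together.
- Enabling feature: ring A has only CH2 groups at C1 and C2 between the oxygenated C3 and the ring-fusion carbon C10, and a cis methyl pair on C4/C5. That is the retron of a [4+2] cycloaddition between a C10=C1–C2=C3(OR) diene and an (E)-C4=C5 tiglyl alkene. C5 and C10 are already joined by the C6–C7–C8–C9 chain of ring B, and the C8 oxygen, carried as an enol ether, places a carbonyl at C6 next to the dienophile.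
- Forward: glutaconaldehyde enolate (C3–C2–C1–C10–C9) → PMB dienyl ether → alkyne (C8, C7) → tigloyl ynone (C6, C5, C4, C14, C15) → methanol adduct. One intramolecular Diels–Alder reaction then closes ring B and ring A together. Transposition, hydrogenation, C9 epimerisation, isopropenylation, PMB removal and double acylation follow.
- Stereochemistry: C9 is set by asymmetric alkynylation and steers the diene face. The (E)-tiglyl geometry gives the cis C4/C5 methyls, the (E,E)-diene the C3/C10 relation, and the endo carbonyl bridge the cis ring fusion. C9 and C7, both alpha to the C8 ketone, are finally brought to their equatorial (β) configurations under thermodynamic control.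

Key step: step 7

Assumption: (R,R)-ProPhenol is taken to be the ligand antipode that gives the (3S)-carbinol 5; should the sense be opposite, the (S,S)-ligand is used with no other change.

**Route**

Step 1
Reactants: 1 potassium (1E,3E)-5-oxopenta-1,3-dien-1-olate (glutaconaldehyde potassium salt)
Product: 2 (2E,4E)-5-[(4-methoxybenzyl)oxy]penta-2,4-dienal
Conditions: 4-MeOC6H4CH2Cl, n-Bu4NI (cat.), DMF, 0 °C → rt
Reagents that add atoms: 4-methoxybenzyl chloride, COc1ccc(CCl)cc1
Why: Williamson-type O-alkylation of the delocalised enolate with a benzylic chloride in a dipolar aprotic solvent should occur at oxygen, as O-acylation and O-silylation of this anion do, and keeps the all-E geometry.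

Step 2
Reactants: 2 (2E,4E)-5-[(4-methoxybenzyl)oxy]penta-2,4-dienal; 3 ethynyltrimethylsilane
Product: 5 (3S,4E,6E)-7-[(4-methoxybenzyl)oxy]-1-(trimethylsilyl)hepta-4,6-dien-1-yn-3-ol, via methylzinc acetylide 4 (not isolated)
Conditions: Me2Zn, (R,R)-ProPhenol (20 mol%), Ph3PO (40 mol%), PhMe, 0 → 4 °C; pH 7 buffer work-up
Reagents that add atoms: none
Why: Catalytic asymmetric alkynylation of an aldehyde (zinc acetylide addition under the catalyst formed from Me2Zn and (R,R)-ProPhenol) should add 1,2 to the dienal and set C9 as (S) by ligand control.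

Step 3
Reactants: 5 (3S,4E,6E)-7-[(4-methoxybenzyl)oxy]-1-(trimethylsilyl)hepta-4,6-dien-1-yn-3-ol
Product: 7 [(3S,4E,6E)-3,7-bis[(4-methoxybenzyl)oxy]hepta-4,6-dien-1-yn-1-yl]trimethylsilane, via sodium alkoxide 6 (not isolated)
Conditions: NaH, THF/DMF, 0 °C; then 4-MeOC6H4CH2Cl, n-Bu4NI (cat.), 0 °C → rt
Reagents that add atoms: 4-methoxybenzyl chloride, COc1ccc(CCl)cc1
Why: Williamson etherification under basic conditions should protect the acid-labile, doubly activated carbinol as a non-migrating ether without touching the C9 configuration.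

Step 4
Reactants: 7 [(3S,4E,6E)-3,7-bis[(4-methoxybenzyl)oxy]hepta-4,6-dien-1-yn-1-yl]trimethylsilane
Product: 8 (3S,4E,6E)-3,7-bis[(4-methoxybenzyl)oxy]hepta-4,6-dien-1-yne
Conditions: K2CO3 (cat.), MeOH, rt
Reagents that add atoms: none
Why: Base-catalysed methanolysis of the C(sp)–Si bond (protodesilylation) should free the terminal alkyne, the alkyl enol ether and the PMB ethers being inert to K2CO3/MeOH.

Step 5
Reactants: 8 (3S,4E,6E)-3,7-bis[(4-methoxybenzyl)oxy]hepta-4,6-dien-1-yne; 9 (E)-2-methylbut-2-enoyl chloride (tigloyl chloride)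
Product: 10 (2E,7S,8E,10E)-7,11-bis[(4-methoxybenzyl)oxy]-3-methylundeca-2,8,10-trien-5-yn-4-one
Conditions: PdCl2(PPh3)2 (2 mol%), CuI (4 mol%), Et3N, THF, rt
Reagents that add atoms: none
Why: Acyl Sonogashira coupling of a terminal alkyne with an acid chloride should give the ynone directly under mildly basic conditions and keep the E geometry of the tigloyl unit.

Step 6
Reactants: 10 (2E,7S,8E,10E)-7,11-bis[(4-methoxybenzyl)oxy]-3-methylundeca-2,8,10-trien-5-yn-4-one
Product: 11 (2E,5E,7S,8E,10E)-6-methoxy-7,11-bis[(4-methoxybenzyl)oxy]-3-methylundeca-2,5,8,10-tetraen-4-one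
Conditions: MeOH (10 equiv), PMe3 (10 mol%), CH2Cl2, 0 °C → rt
Reagents that add atoms: methanol, CO
Why: Phosphine-catalysed oxa-Michael addition of methanol to the ynone should place the methoxy group on C8 (the β carbon) and, being reversible, give the more stable E enol ether with C9 cis to the C6 carbonyl, the geometry that ring B needs.

Step 7
Reactants: 11 (2E,5E,7S,8E,10E)-6-methoxy-7,11-bis[(4-methoxybenzyl)oxy]-3-methylundeca-2,5,8,10-tetraen-4-one
Product: 12 8-methoxy-3α,9α-bis[(4-methoxybenzyl)oxy]-11,12,13-trinor-10βH-eremophila-1,7-dien-6-one (cis-fused; 4β,5β-dimethyl)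
Conditions: PhMe (0.01 M), BHT (cat.), 110 °C, sealed tube
Reagents that add atoms: none
Why: Thermal, concerted but asynchronous intramolecular Diels–Alder reaction of the (1E,3E)-1-alkoxydiene C10=C1–C2=C3 with the (E)-tiglyl alkene C4=C5, which is activated by the cross-conjugated C6 carbonyl of the vinylogous ester; the closest known type is the cyclisation of 1,7,9-decatrien-3-ones, which carry the activating carbonyl inside the bridge and give cis-fused octalones. Ring A is the cyclohexene of the suprafacial [4+2] itself (bonds C3–C4 and C5–C10), and ring B is closed by the same C5–C10 bond across the four-atom bridge C6–C7–C8–C9 in the fused, bridge-endo mode. The cis C14/C15 methyl pair on C5/C4 follows from the E geometry of the dienophile, the trans relation of the C3 oxygen to H10 from the E,E geometry of the diene, and the cis ring fusion (H10 syn to C14) from the endo position of the carbonyl-bearing bridge. The absolute sense comes from C9: its PMB ether should take the pseudo-equatorial site of the forming ring B because the pseudo-axial site collides with C14, which fixes the diene face and gives the target configuration at C3, C4, C5 and C10 with the C9 oxygen trans to C14 (9α, corrected in step 10). Regiochemistry needs no electronic help, since only the C10-to-C5/C3-to-C4 pairing is allowed by the bridge length, the enol ether C7=C8 cannot be reached by the diene, and high dilution suppresses dimerisation.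

Step 8
Reactants: 12 8-methoxy-3α,9α-bis[(4-methoxybenzyl)oxy]-11,12,13-trinor-10βH-eremophila-1,7-dien-6-one
Product: 14 3α,9α-bis[(4-methoxybenzyl)oxy]-11,12,13-trinor-10βH-eremophila-1,6-dien-8-one, via C6 allylic alcohol 13 (not isolated)
Conditions: i-Bu2AlH, CH2Cl2, −78 °C; then 1 M HCl, THF, 0 °C
Reagents that add atoms: water, O
Why: Stork–Danheiser-type 1,3-carbonyl transposition: 1,2-reduction of the vinylogous ester carbonyl at C6, then acid hydrolysis of the 3-methoxy allylic alcohol with loss of water, should move the carbonyl to C8 and leave C6=C7, so the activating oxygen is removed without a separate deoxygenation.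

Step 9
Reactants: 14 3α,9α-bis[(4-methoxybenzyl)oxy]-11,12,13-trinor-10βH-eremophila-1,6-dien-8-one
Product: 15 3α,9α-bis[(4-methoxybenzyl)oxy]-11,12,13-trinor-10βH-eremophilan-8-one
Conditions: H2 (1 atm), Pd/C (10%), pyridine (0.5 equiv), EtOAc, rt
Reagents that add atoms: none
Why: Heterogeneous catalytic hydrogenation should saturate the two disubstituted alkenes (C1=C2 and the enone C6=C7) while pyridine suppresses hydrogenolysis of the PMB ethers; no stereocenter is formed.

Step 10
Reactants: 15 3α,9α-bis[(4-methoxybenzyl)oxy]-11,12,13-trinor-10βH-eremophilan-8-one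
Product: 16 3α,9β-bis[(4-methoxybenzyl)oxy]-11,12,13-trinor-10βH-eremophilan-8-one
Conditions: NaOMe (0.3 equiv), MeOH/THF, rt
Reagents that add atoms: none
Why: Base-mediated epimerisation through the C8–C9 enolate is thermodynamically driven: with the ring A substituents equatorial, the 9β ether is equatorial on ring B whereas the 9α ether is axial and syn to the axial C4–C5 bond, and an alkyl ether can neither migrate nor transpose the ketone.

Step 11
Reactants: 16 3α,9β-bis[(4-methoxybenzyl)oxy]-11,12,13-trinor-10βH-eremophilan-8-one; 17 2-bromopropene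
Product: 19 3α,9β-bis[(4-methoxybenzyl)oxy]-10βH-eremophil-11-en-8-one (7β-isopropenyl), via lithium enolate 18 (not isolated)
Conditions: LiN(SiMe3)2 (2.2 equiv), THF, −78 °C; then Pd2(dba)3 (2.5 mol%), P(t-Bu)3 (10 mol%), 2-bromopropene, THF/PhMe, rt; AcOH quench at −78 °C
Reagents that add atoms: none
Why: Palladium-catalysed α-alkenylation of a ketone enolate: the kinetic enolate should form at the C7 methylene and not at the hindered, alkoxy-bearing C9, and C7 should end with the isopropenyl group equatorial (β), the stable epimer, because the more acidic product is held as its enolate and reprotonated at C7 on quenching (alpha protonation keeps the alkene out of conjugation).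

Step 12
Reactants: 19 3α,9β-bis[(4-methoxybenzyl)oxy]-10βH-eremophil-11-en-8-one
Product: 20 3α,9β-dihydroxy-10βH-eremophil-11-en-8-one
Conditions: DDQ (3 equiv), CH2Cl2/pH 7 buffer, 0 °C → rt
Reagents that add atoms: none
Why: Oxidative cleavage of both PMB ethers with DDQ under buffered conditions is neutral enough for the β,γ-unsaturated ketone and leaves all stereocenters untouched.

Step 13
Reactants: 20 3α,9β-dihydroxy-10βH-eremophil-11-en-8-one; 21 3-methylbut-2-enoyl chloride (two equivalents are consumed, one per hydroxyl group)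
Product: 22 3α,9β-bis(3-methylbut-2-enoyloxy)-10βH-eremophil-11-en-8-one (CNP0264508.1)
Conditions: 21 (3 equiv), pyridine, DMAP (cat.), CH2Cl2, 0 °C → rt
Reagents that add atoms: 3-methylbut-2-enoyl chloride (the second equivalent of 21), CC(C)=CC(Cl)=O
Why: Pyridine/DMAP-mediated acylation of both secondary alcohols, each by one equivalent of the acid chloride, should give the two 3-methylbut-2-enoates in one operation with retention at C3 and C9, pyridine being too weak a base to deconjugate the acyl group.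

**Compound list**

1 | potassium (1E,3E)-5-oxopenta-1,3-dien-1-olate | [K+].[O-]/C=C/C=C/C=O | starting material
2 | (2E,4E)-5-[(4-methoxybenzyl)oxy]penta-2,4-dienal | O=C/C=C/C=C/OCc1ccc(OC)cc1 | intermediate
3 | ethynyltrimethylsilane | C[Si](C)(C)C#C | starting material
4 | methyl[(trimethylsilyl)ethynyl]zinc | C[Zn]C#C[Si](C)(C)C | intermediate
5 | (3S,4E,6E)-7-[(4-methoxybenzyl)oxy]-1-(trimethylsilyl)hepta-4,6-dien-1-yn-3-ol | C[Si](C)(C)C#C[C@@H](O)/C=C/C=C/OCc1ccc(OC)cc1 | intermediate
6 | sodium alkoxide of 5 | C[Si](C)(C)C#C[C@@H]([O-])/C=C/C=C/OCc1ccc(OC)cc1.[Na+] | intermediate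
7 | [(3S,4E,6E)-3,7-bis[(4-methoxybenzyl)oxy]hepta-4,6-dien-1-yn-1-yl]trimethylsilane | C[Si](C)(C)C#C[C@@H](OCc1ccc(OC)cc1)/C=C/C=C/OCc1ccc(OC)cc1 | intermediate
8 | (3S,4E,6E)-3,7-bis[(4-methoxybenzyl)oxy]hepta-4,6-dien-1-yne | C#C[C@@H](OCc1ccc(OC)cc1)/C=C/C=C/OCc1ccc(OC)cc1 | intermediate
9 | (E)-2-methylbut-2-enoyl chloride | C/C=C(\C)C(Cl)=O | starting material
10 | (2E,7S,8E,10E)-7,11-bis[(4-methoxybenzyl)oxy]-3-methylundeca-2,8,10-trien-5-yn-4-one | C/C=C(\C)C(=O)C#C[C@@H](OCc1ccc(OC)cc1)/C=C/C=C/OCc1ccc(OC)cc1 | intermediate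
11 | (2E,5E,7S,8E,10E)-6-methoxy-7,11-bis[(4-methoxybenzyl)oxy]-3-methylundeca-2,5,8,10-tetraen-4-one | C/C=C(\C)C(=O)/C=C(/OC)[C@@H](OCc1ccc(OC)cc1)/C=C/C=C/OCc1ccc(OC)cc1 | intermediate
12 | 8-methoxy-3α,9α-bis[(4-methoxybenzyl)oxy]-11,12,13-trinor-10βH-eremophila-1,7-dien-6-one | C1C(=O)[C@@]2(C)[C@H](C=C[C@@H](OCc3ccc(OC)cc3)[C@@H]2C)[C@H](OCc3ccc(OC)cc3)C=1OC | intermediate
13 | 8-methoxy-3α,9α-bis[(4-methoxybenzyl)oxy]-11,12,13-trinor-10βH-eremophila-1,7-dien-6-ol (C6 unassigned) | C1C(O)[C@@]2(C)[C@H](C=C[C@@H](OCc3ccc(OC)cc3)[C@@H]2C)[C@H](OCc3ccc(OC)cc3)C=1OC | intermediate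
14 | 3α,9α-bis[(4-methoxybenzyl)oxy]-11,12,13-trinor-10βH-eremophila-1,6-dien-8-one | C1=C[C@@]2(C)[C@H](C=C[C@@H](OCc3ccc(OC)cc3)[C@@H]2C)[C@H](OCc3ccc(OC)cc3)C1=O | intermediate
15 | 3α,9α-bis[(4-methoxybenzyl)oxy]-11,12,13-trinor-10βH-eremophilan-8-one | C1C[C@@]2(C)[C@H](CC[C@@H](OCc3ccc(OC)cc3)[C@@H]2C)[C@H](OCc3ccc(OC)cc3)C1=O | intermediate
16 | 3α,9β-bis[(4-methoxybenzyl)oxy]-11,12,13-trinor-10βH-eremophilan-8-one | C1C[C@@]2(C)[C@H](CC[C@@H](OCc3ccc(OC)cc3)[C@@H]2C)[C@@H](OCc3ccc(OC)cc3)C1=O | intermediate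
17 | 2-bromopropene | C=C(C)Br | starting material
18 | lithium C7=C8 enolate of 16 | C1C[C@@]2(C)[C@H](CC[C@@H](OCc3ccc(OC)cc3)[C@@H]2C)[C@@H](OCc3ccc(OC)cc3)C=1[O-].[Li+] | intermediate
19 | 3α,9β-bis[(4-methoxybenzyl)oxy]-10βH-eremophil-11-en-8-one | C=C(C)[C@H]1C[C@@]2(C)[C@H](CC[C@@H](OCc3ccc(OC)cc3)[C@@H]2C)[C@@H](OCc3ccc(OC)cc3)C1=O | intermediate
20 | 3α,9β-dihydroxy-10βH-eremophil-11-en-8-one | C=C(C)[C@H]1C[C@@]2(C)[C@H](CC[C@@H](O)[C@@H]2C)[C@@H](O)C1=O | intermediate
21 | 3-methylbut-2-enoyl chloride | CC(C)=CC(Cl)=O | starting material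
22 | 3α,9β-bis(3-methylbut-2-enoyloxy)-10βH-eremophil-11-en-8-one | C=C(C)[C@H]1C[C@@]2(C)[C@H](CC[C@@H](OC(=O)C=C(C)C)[C@@H]2C)[C@@H](OC(=O)C=C(C)C)C1=O | target

**Step count and risks**

Total steps: 13. Longest linear sequence: 13 steps (from 1).

Step 7. The vinylogous ester carbonyl is a weak activator and the alkoxy-bearing diene terminus is electronically mismatched, so cyclisation may be slow, with competing E/Z isomerisation of the enol ether or erosion of endo (cis-fusion) selectivity. The fallback sets out from 10 and returns at 14. Semihydrogenation of the ynone (H2, Pd/CaCO3 poisoned with Pb(OAc)2, quinoline) should give the (Z)-enone, (2E,5Z,7S,8E,10E)-7,11-bis[(4-methoxybenzyl)oxy]-3-methylundeca-2,5,8,10-tetraen-4-one F1. As a true 1,7,9-decatrien-3-one with ketone-level activation this should cyclise near room temperature, under the same C9 control, to the cis-fused 3α,9α-bis[(4-methoxybenzyl)oxy]-11,12,13-trinor-10βH-eremophila-1,7-dien-6-one F2. Nucleophilic epoxidation (H2O2, NaOH, MeOH) to the 7,8-epoxy ketone F3, Wharton transposition (N2H4·H2O, AcOH) to the allylic alcohol 3α,9α-bis[(4-methoxybenzyl)oxy]-11,12,13-trinor-10βH-eremophila-1,6-dien-8-ol F4, and MnO2 oxidation then lead to 14.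

Step 11. Enolisation may occur partly toward C9, a second alkenylation may follow, or base may move the new double bond into conjugation with the ketone. The fallback sets out from 16 and returns at 19. The kinetic enolate (LiN(i-Pr)2, THF, −78 °C) is trapped with acetone in an aldol addition to give 11-hydroxy-3α,9β-bis[(4-methoxybenzyl)oxy]-10βH-eremophilan-8-one F5. Dehydration of the tertiary alcohol with SOCl2/pyridine at low temperature, which should take a methyl hydrogen, gives 19.

Step 6. Base generated in the phosphine cycle may isomerise the ynone to an allenone at the doubly activated C9–H, with partial loss of the C9 configuration, or the wrong enol ether geometry may persist. The fallback sets out from 8 and returns at 11, bypassing 10. Deprotonation (n-BuLi) and methyl chloroformate give methyl (4S,5E,7E)-4,8-bis[(4-methoxybenzyl)oxy]octa-5,7-dien-2-ynoate F6. Methanol addition under PBu3 catalysis, which is well behaved on ynoates, gives methyl (2E,4S,5E,7E)-3-methoxy-4,8-bis[(4-methoxybenzyl)oxy]octa-2,5,7-trienoate F7. MeNH(OMe)·HCl with i-PrMgCl gives the Weinreb amide (2E,4S,5E,7E)-N,3-dimethoxy-4,8-bis[(4-methoxybenzyl)oxy]-N-methylocta-2,5,7-trienamide F8. Addition of (E)-but-2-en-2-yllithium (from (E)-2-bromobut-2-ene and t-BuLi) then gives 11.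

**Further compounds**

F1 | step 7 | (2E,5Z,7S,8E,10E)-7,11-bis[(4-methoxybenzyl)oxy]-3-methylundeca-2,5,8,10-tetraen-4-one | C/C=C(\C)C(=O)/C=C\[C@@H](OCc1ccc(OC)cc1)/C=C/C=C/OCc1ccc(OC)cc1
F2 | step 7 | 3α,9α-bis[(4-methoxybenzyl)oxy]-11,12,13-trinor-10βH-eremophila-1,7-dien-6-one | C1C(=O)[C@@]2(C)[C@H](C=C[C@@H](OCc3ccc(OC)cc3)[C@@H]2C)[C@H](OCc3ccc(OC)cc3)C=1
F3 | step 7 | 7,8-epoxy-3α,9α-bis[(4-methoxybenzyl)oxy]-11,12,13-trinor-10βH-eremophil-1-en-6-one | O1C2C(=O)[C@@]3(C)[C@H](C=C[C@@H](OCc4ccc(OC)cc4)[C@@H]3C)[C@H](OCc4ccc(OC)cc4)C12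
F4 | step 7 | 3α,9α-bis[(4-methoxybenzyl)oxy]-11,12,13-trinor-10βH-eremophila-1,6-dien-8-ol | C1=C[C@@]2(C)[C@H](C=C[C@@H](OCc3ccc(OC)cc3)[C@@H]2C)[C@H](OCc3ccc(OC)cc3)C1O
F5 | step 11 | 11-hydroxy-3α,9β-bis[(4-methoxybenzyl)oxy]-10βH-eremophilan-8-one | CC(C)(O)[C@H]1C[C@@]2(C)[C@H](CC[C@@H](OCc3ccc(OC)cc3)[C@@H]2C)[C@@H](OCc3ccc(OC)cc3)C1=O
F6 | step 6 | methyl (4S,5E,7E)-4,8-bis[(4-methoxybenzyl)oxy]octa-5,7-dien-2-ynoate | COC(=O)C#C[C@@H](OCc1ccc(OC)cc1)/C=C/C=C/OCc1ccc(OC)cc1
F7 | step 6 | methyl (2E,4S,5E,7E)-3-methoxy-4,8-bis[(4-methoxybenzyl)oxy]octa-2,5,7-trienoate | COC(=O)/C=C(/OC)[C@@H](OCc1ccc(OC)cc1)/C=C/C=C/OCc1ccc(OC)cc1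
F8 | step 6 | (2E,4S,5E,7E)-N,3-dimethoxy-4,8-bis[(4-methoxybenzyl)oxy]-N-methylocta-2,5,7-trienamide | CON(C)C(=O)/C=C(/OC)[C@@H](OCc1ccc(OC)cc1)/C=C/C=C/OCc1ccc(OC)cc1
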